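## Structural features

The target is a sesquiterpenoid joined to a pentasubstituted arene: a cis-fused decalin (ring A C1–C5/C10 with the gem-dimethyl carbon C4, ring B C5–C10) linked through an exocyclic trisubstituted C9=C11 alkene to C1′ of a 2,4,5-trihydroxybenzaldehyde (C1′ is C3 of the benzaldehyde, the formyl group sits on C5′). There are three stereocentres, (5R,8S,10S). Quaternary C10 is flanked by the ring-fusion CH C5 and by sp2 C9; C8 stands in a 1,3-relationship to C10 across C9. H-5, CH3-10 and CH3-8 all lie on one face, and the alkene is E, with the arene turned away from C10. The fragile parts are the hydroxyquinol (air oxidation to a quinone), the aldehyde, and the electron-rich styrene-type alkene, which on protonation gives a C9 or C11 cation that can be trapped by the ortho phenol or can migrate into the ring and scramble C8. The real difficulty is the cis ring fusion at a quaternary carbon, set next to a crowded exocyclic alkene of defined geometry, with C8 correctly related to both. The key step exploits C4 as a tertiary cation site, the C5–C10 bond as a former Z alkene and C9=C11 as a styrene terminator, so that rings A and B, C5 and C10 arise in one operation from an acyclic chain that carries only C8.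

## Logic of the disconnections

23 to 22: the three phenolic O–isopropyl bonds are cut last. The free hydroxyquinol is air-sensitive and would quench every base and Lewis acid used earlier, whereas secondary alkyl aryl ethers survive organolithiums, SnCl4 at low temperature and hydride. The gain is a robust, chromatographable series. The demand on the forward step is that ether cleavage must spare the C9=C11 alkene and the aldehyde, hence a low-temperature Lewis acid and a basic quench.

22 to 21 to 20: no skeletal bond is cut; the C5′ substituent is taken back from formyl through hydroxymethyl to the methyl ester. An aldehyde would not survive the olefination base or the chlorinating reagent, while the ester lowers the nucleophilicity of the ring itself in the cyclisation. It is meta to C1′, so it does not withdraw from the benzylic C11 position by resonance. The forward steps must reduce without touching the alkene and oxidise without going past the aldehyde.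

20 to 19: the C4–C5 and C9–C10 bonds are cut, opening rings A and B and removing C5 and C10 as stereocentres. This is the largest simplification of the route: 19 is acyclic and its only stereocentre is C8. 19 is kept as tertiary chloride, methyl ester and tris(isopropyl) ether, because the chloride can be ionised without any protic acid and the two ortho ethers make the styrene a fast terminator. The forward step must ionise C4 only, add anti across the Z C5=C10 alkene in a near-concerted way and let C8 choose the face; a proton trap and high dilution serve this.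

19 to 18: the C4–Cl bond is cut to the tertiary alcohol. A tertiary chloride would not survive the bases used before, so it is made last and used at once. The forward step must substitute a tertiary hydroxyl without free acid and without premature ionisation.

18 to 11 and 17: the C9=C11 alkene is cut into a sulfone carbanion at C9 and an aryl aldehyde at C11. This is the most convergent cut and brings the ester-bearing arene in only after all organomagnesium chemistry is finished. It places the carbanion β to C8, so that no epimerisable α-methyl aldehyde is ever made. The demand is E selectivity and tolerance of the tertiary hydroxyl and the ester.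

17 to 16 to 15 to 13 to 12: the C5′–CO2CH3 bond is cut to C5′–Br, C5′–Br to C5′–H, the C1′–CHO bond to C1′–H, and the three O–isopropyl bonds to the triol. Each cut uses the innate selectivity of the ring: metalation between two ether oxygens for C1′, bromination para and ortho to ether oxygens for C5′. The demand is clean regiocontrol in both substitutions.

11 to 10 to 9 to 8: the two S–O bonds, the C9–S bond and the O–Si bond are cut in turn, leading back to a silyl-protected primary alcohol. These are functional-group changes at C9 only; the forward steps must leave the Z alkene and the tertiary alcohol alone.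

8 to 4 and 6 (through 7): the C6–C7 bond is cut between an allylic electrophile and an alkylmagnesium nucleophile. This divides the chain into a ten-carbon unit that already contains the Z C5=C10 alkene and C4 at the right oxidation level, and a three-carbon unit that carries C8. The demand is substitution at the CH2 terminus (not at the γ-carbon) with retention of Z geometry.

4 to 3 to 1, and 6 to 5: the C6–Cl bond is cut to the allylic alcohol, the C4–OH bond to the distal alkene of 1, and the O–Si bond of 6 to 5. The forward steps need site-selective hydration of the distal alkene, which the allylic oxygen secures by deactivating the proximal one, and chlorination of the primary allylic hydroxyl only.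

## Other disconnections considered

Alternative 1: The cut is the C9–C10 bond alone; ring A is kept as an isophorone-type enone and ring B is closed onto it. In the forward sense DBU would deprotonate the primary nitroalkane of (4R)-3,5,5-trimethyl-4-[(3S)-3-methyl-4-nitrobutyl]cyclohex-2-en-1-one A1, and the nitronate would add 6-exo to the enone β-carbon C10 to give the cis-fused nitrodecalinone A2.
- In favour: the three-atom tether on C5 can reach C10 only from its own face, so the cis fusion is enforced by geometry and does not depend on a concerted cascade. On this point the alternative is the better of the two. The conditions are mild and basic, no cation is formed that could rearrange, and the nitro group is a handle at C9 (Nef reaction to the ketone).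
- Against: the acceptor is β,β-disubstituted, so the addition that creates quaternary C10 is slow and reversible. A1 needs both C5 and C8 set beforehand, whereas the chosen plan buys only C8. After the closure the C2 carbonyl must be removed, and the arylmethylidene must be built on a C9 carbonyl flanked by C10 and C8, where neither the exocyclic position nor the E geometry of the alkene is assured and C8 becomes epimerisable.
- Comparison: structurally both reach the cis-decalin with both methyl groups. Mechanistically the alternative is anionic and under thermodynamic control and forms one bond and one ring, while the chosen plan is kinetic and forms two bonds, two rings and the alkene. In step count the alternative is the longer, since deoxygenation, Nef reaction, aryl addition, dehydration and arene adjustment all follow its key step.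

Alternative 2: The cuts are C5–C6 and C9–C10; ring B is assembled by cycloaddition onto ring A. In the forward sense 2,4,4-trimethylcyclohex-2-en-1-one A3, bound to a chiral oxazaborolidinium triflimide, would take up tert-butyldimethyl{[(1E)-2-methylbuta-1,3-dien-1-yl]oxy}silane A4 in an endo Diels–Alder reaction to give the octalone A5.
- In favour: suprafacial addition guarantees the cis fusion, which is at least the equal of the chosen plan in certainty. The absolute configuration of C5 and C10 comes from a catalyst and two achiral, simple partners, which is better than relying on a chiral building block. The regiochemistry follows from the 1-oxygenated diene, and the step is convergent.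
- Against: A3 carries an α-methyl group and its β-carbon C5 is neopentyl, so the cycloaddition is sterically very demanding even with strong activation. C8 is not set (it stays sp2 in A5 and would need a later face-selective hydrogenation). The C1 carbonyl has no counterpart in the target and must be removed, and the C9 oxygen must still be turned into the arylmethylidene on a hindered ketone.
- Comparison: in structure the alternative delivers the ring fusion but not C8, the alkene or the arene. In mechanism a concerted pericyclic step under catalyst control is more predictable for the fusion than a cationic cascade under substrate control. In step economy the short access to A5 is outweighed by the long sequence after it, so the chosen plan should be shorter overall.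

Alternative 3: The cuts are C11–C1′ and C8–C9; arene and ring B are introduced together on a preformed ring A. In the forward sense the aryl–rhodium species formed from [3-(dimethoxymethyl)-2,5,6-tris(methoxymethoxy)phenyl]boronic acid A7 and a monovalent rhodium catalyst such as [Rh(OH)(cod)]2 would add syn across the terminal alkyne of methyl (2E)-5-[(1R,2S)-2-ethynyl-2,6,6-trimethylcyclohexyl]pent-2-enoate A6, and the alkenyl–rhodium would add to the enoate to give A8.
- In favour: the E geometry of C9=C11 follows directly from syn carbometalation, which is better than the chosen plan, where it rests on a thermodynamic preference. The arene is joined late under nearly neutral conditions, so acetal protecting groups can be used and no BCl3 is needed at the end. A chiral ligand could control C8.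
- Against: the hard problem, the cis relationship of H-5 and the C10 methyl at a quaternary carbon, is not solved by the key step but moved into the synthesis of A6. Closure of a six-membered ring by alkenyl–rhodium conjugate addition is less favourable than the five-membered closures typical of this reaction type. A7 has two ortho alkoxy groups and is prone to protodeboronation and slow transmetalation. C8 arrives bearing CH2CO2CH3, one carbon too many, so a decarboxylative degradation must follow.
- Comparison: in structure the alternative covers arene, alkene and C8, while the chosen plan covers rings A and B, C5 and C10. In mechanism its geometry control is better and its ring-size preference worse. In step economy the preparation of A6 and the side-chain degradation make it the longer route.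

Key step: step 14

Remark: positions are numbered as in the terpenoid skeleton in all compounds, acyclic ones included (C1–C10 decalin carbons, C11 the alkene CH, C1′–C6′ the arene with C1′ on C11 and the carbonyl carbon on C5′).
Remark: the descriptors were checked against the structures: C3 of 19 (S) is C8 of 23 (S), and the product with H-5, CH3-10 and CH3-8 on one face is (5R,8S,10S); no structure needed correction.
Remark: nerol, (2R)-3-bromo-2-methylpropan-1-ol and benzene-1,2,4-triol are taken as commercial.

Step 1
Reactants: 1 nerol, (2Z)-3,7-dimethylocta-2,6-dien-1-ol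
Product: 3 (2Z)-3,7-dimethyloct-2-ene-1,7-diol, via organomercurial acetate 2 (not isolated)
Conditions: Hg(OAc)2, THF/H2O, 0 °C to rt; then aq. NaOH, NaBH4, 0 °C
Reagents that add atoms: water, O
Why: Markovnikov oxymercuration–demercuration; divalent mercury attacks the distal trisubstituted alkene because the C5=C10 alkene is deactivated by the allylic oxygen, water opens the mercurinium ion at the tertiary carbon, and NaBH4 replaces mercury by hydrogen. The Z alkene is not involved.

Step 2
Reactants: 3 (2Z)-3,7-dimethyloct-2-ene-1,7-diol
Product: 4 (6Z)-8-chloro-2,6-dimethyloct-6-en-2-ol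
Conditions: N-chlorosuccinimide, Me2S, CH2Cl2, −30 to 0 °C
Reagents that add atoms: N-chlorosuccinimide, O=C1CCC(=O)N1Cl
Why: Corey–Kim chlorination; the chlorosulfonium salt activates only the unhindered primary allylic hydroxyl, and chloride displaces it by SN2 without allylic transposition or loss of Z geometry. The tertiary hydroxyl cannot be displaced in this way; 4 is used promptly.

Step 3
Reactants: 5 (2R)-3-bromo-2-methylpropan-1-ol
Product: 6 [(2R)-3-bromo-2-methylpropoxy](tert-butyl)dimethylsilane
Conditions: tert-butyl(chloro)dimethylsilane, imidazole, CH2Cl2, 0 °C to rt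
Reagents that add atoms: tert-butyl(chloro)dimethylsilane, CC(C)(C)[Si](C)(C)Cl
Why: standard silylation of a primary alcohol; the stereocentre (the future C8) is not touched.

Step 4
Reactants: 6 [(2R)-3-bromo-2-methylpropoxy](tert-butyl)dimethylsilane; 4 (6Z)-8-chloro-2,6-dimethyloct-6-en-2-ol
Product: 8 (6Z,10S)-11-{[tert-butyl(dimethyl)silyl]oxy}-2,6,10-trimethylundec-6-en-2-ol, via alkylmagnesium bromide 7 (not isolated)
Conditions: 6, Mg, THF, 40 °C; separately 4, MeMgCl (1.0 equiv), THF, −30 °C; then Li2CuCl4 (2 mol%) and 7 (1.3 equiv), −78 to 0 °C; aq. NH4Cl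
Reagents that add atoms: none
Why: copper-catalysed cross-coupling of an alkylmagnesium halide with a primary allylic chloride, forming the C6–C7 bond; the hydroxyl of 4 is first turned into its magnesium alkoxide by MeMgCl. Attack at the γ-carbon would create a quaternary centre, so substitution at the CH2Cl carbon is expected, with the alkene geometry unchanged. The stereocentre is β to magnesium and is not affected.

Step 5
Reactants: 8 (6Z,10S)-11-{[tert-butyl(dimethyl)silyl]oxy}-2,6,10-trimethylundec-6-en-2-ol
Product: 9 (2S,5Z)-2,6,10-trimethylundec-5-ene-1,10-diol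
Conditions: Bu4NF, THF, 0 °C to rt
Reagents that add atoms: none
Why: fluoride-induced cleavage of the primary silyl ether; nothing else in the molecule responds to fluoride.

Step 6
Reactants: 9 (2S,5Z)-2,6,10-trimethylundec-5-ene-1,10-diol
Product: 10 (6Z,10S)-2,6,10-trimethyl-11-[(1-phenyl-1H-tetrazol-5-yl)sulfanyl]undec-6-en-2-ol
Conditions: 1-phenyl-1H-tetrazole-5-thiol, PPh3, diisopropyl azodicarboxylate, THF, 0 °C to rt
Reagents that add atoms: 1-phenyl-1H-tetrazole-5-thiol, Sc1nnnn1-c1ccccc1
Why: Mitsunobu thioetherification; only the primary hydroxyl forms an alkoxyphosphonium ion that the thiolate can displace, the tertiary hydroxyl is inert. The adjacent stereocentre is not a reacting centre.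

Step 7
Reactants: 10 (6Z,10S)-2,6,10-trimethyl-11-[(1-phenyl-1H-tetrazol-5-yl)sulfanyl]undec-6-en-2-ol
Product: 11 (6Z,10S)-2,6,10-trimethyl-11-[(1-phenyl-1H-tetrazol-5-yl)sulfonyl]undec-6-en-2-ol
Conditions: (NH4)6Mo7O24·4H2O (cat.), 30% H2O2, EtOH, 0 °C to rt
Reagents that add atoms: hydrogen peroxide, OO
Why: molybdate-catalysed oxidation of the sulfide to the sulfone; the peroxomolybdate oxidises sulfur far faster than an unactivated trisubstituted alkene, and the reaction is stopped once the sulfoxide is consumed.

Step 8
Reactants: 12 benzene-1,2,4-triol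
Product: 13 1,2,4-triisopropoxybenzene
Conditions: 2-bromopropane (excess), K2CO3, DMF, 70 °C, argon
Reagents that add atoms: 2-bromopropane, CC(C)Br
Why: Williamson ether synthesis on all three phenols; exclusion of air prevents oxidation of the triol to the hydroxyquinone before alkylation.

Step 9
Reactants: 13 1,2,4-triisopropoxybenzene
Product: 15 2,3,6-triisopropoxybenzaldehyde, via aryllithium 14 (not isolated)
Conditions: n-BuLi, TMEDA, THF, 0 °C to rt; then DMF, −78 °C to rt; aq. NH4Cl
Reagents that add atoms: N,N-dimethylformamide, CN(C)C=O
Why: directed ortho-metalation; the CH between two ether oxygens is the most acidic and is doubly coordinated, so lithiation there (the future C1′) is expected, and DMF formylates the aryllithium.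

Step 10
Reactants: 15 2,3,6-triisopropoxybenzaldehyde
Product: 16 3-bromo-2,5,6-triisopropoxybenzaldehyde
Conditions: N-bromosuccinimide, MeCN, 0 °C to rt
Reagents that add atoms: N-bromosuccinimide, O=C1CCC(=O)N1Br
Why: electrophilic aromatic bromination; C5′ is para to one ether oxygen, ortho to another and meta to the formyl group. The only other free position is para to the formyl group and activated by one oxygen only.

Step 11
Reactants: 16 3-bromo-2,5,6-triisopropoxybenzaldehyde
Product: 17 methyl 3-formyl-2,4,5-triisopropoxybenzoate
Conditions: Pd(OAc)2 (cat.), Xantphos (cat.), CO (1 atm), MeOH, Et3N, 70 °C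
Reagents that add atoms: carbon monoxide, [C-]#[O+]; methanol, CO
Why: palladium-catalysed methoxycarbonylation of an aryl bromide: oxidative addition of zerovalent palladium, CO insertion and methanolysis of the acyl complex. The aldehyde is inert under these conditions.

Step 12
Reactants: 11 (6Z,10S)-2,6,10-trimethyl-11-[(1-phenyl-1H-tetrazol-5-yl)sulfonyl]undec-6-en-2-ol; 17 methyl 3-formyl-2,4,5-triisopropoxybenzoate
Product: 18 methyl 3-[(1E,3S,6Z)-11-hydroxy-3,7,11-trimethyldodeca-1,6-dien-1-yl]-2,4,5-triisopropoxybenzoate
Conditions: KN(SiMe3)2 (1.5 equiv) added to 11 and 17, THF, −78 °C to rt; aq. NH4Cl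
Reagents that add atoms: none
Why: Julia–Kocienski olefination forming C9=C11: the sulfonyl carbanion adds to the aldehyde, and Smiles rearrangement with loss of SO2 and the tetrazolone gives the alkene, expected E for an electron-rich aryl aldehyde. C8 is β to the carbanion and cannot epimerise. The sulfone α-CH is more acidic than the tertiary hydroxyl, so no protection is needed.

Step 13
Reactants: 18 methyl 3-[(1E,3S,6Z)-11-hydroxy-3,7,11-trimethyldodeca-1,6-dien-1-yl]-2,4,5-triisopropoxybenzoate
Product: 19 methyl 3-[(1E,3S,6Z)-11-chloro-3,7,11-trimethyldodeca-1,6-dien-1-yl]-2,4,5-triisopropoxybenzoate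
Conditions: 1-chloro-N,N,2-trimethylprop-1-en-1-amine, CH2Cl2, 0 °C; filtration through basic Al2O3, used at once
Reagents that add atoms: 1-chloro-N,N,2-trimethylprop-1-en-1-amine, CC(C)=C(Cl)N(C)C
Why: deoxychlorination of a tertiary alcohol with an α-chloroenamine under neutral conditions; the alcohol adds to the keteniminium form and the alkoxyiminium chloride collapses by ion-pair return to the tertiary chloride and the amide. No free acid is formed that could protonate either alkene.

Step 14
Reactants: 19 methyl 3-[(1E,3S,6Z)-11-chloro-3,7,11-trimethyldodeca-1,6-dien-1-yl]-2,4,5-triisopropoxybenzoate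
Product: 20 methyl 2,4,5-triisopropoxy-3-{(E)-[(2S,4aR,8aS)-2,5,5,8a-tetramethyloctahydronaphthalen-1(2H)-ylidene]methyl}benzoate
Conditions: SnCl4 (2.5 equiv), 2,6-di-tert-butyl-4-methylpyridine (1.5 equiv), CH2Cl2 (0.005 M), −78 to −40 °C; aq. NaHCO3
Reagents that add atoms: none
Why: SnCl4 abstracts chloride from C4 and the developing tertiary cation is taken up by the Z C5=C10 alkene as it forms, the C10 cation is trapped by styrene carbon C9, and the benzylic C11 cation loses H-9 to the hindered pyridine; the closest known reaction type is the Lewis acid-initiated cation–olefin polyene cyclisation with arylalkene termination. Ring A closes 6-endo through a chair, both alkene carbons becoming ring atoms. Ring B closes 6-exo with respect to the styrene, again through a chair. C5 and C10 are set together: antiperiplanar addition of C4 and C9 across the alkene turns its Z geometry into the cis relationship of H-5 and CH3-10. Their absolute sense is set by C8, whose methyl group takes the equatorial position in the ring B chair because the axial one would clash with C1 of ring A, which is axial on ring B; this places it cis to CH3-10. The step needs ionisation at C4 only and a fast terminator: aprotic conditions and the proton trap keep both alkenes unprotonated, the two ortho ether oxygens make the styrene nucleophilic, and the ester (used with excess SnCl4, since it binds one equivalent) keeps the ring itself from reacting. Only H-9 can be lost, so one alkene regioisomer is expected, and A1,3 strain should turn the arene away from quaternary C10 (E).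

Step 15
Reactants: 20 methyl 2,4,5-triisopropoxy-3-{(E)-[(2S,4aR,8aS)-2,5,5,8a-tetramethyloctahydronaphthalen-1(2H)-ylidene]methyl}benzoate
Product: 21 (2,4,5-triisopropoxy-3-{(E)-[(2S,4aR,8aS)-2,5,5,8a-tetramethyloctahydronaphthalen-1(2H)-ylidene]methyl}phenyl)methanol
Conditions: iBu2AlH (3 equiv), CH2Cl2, −78 to 0 °C; aq. KNaC4H4O6
Reagents that add atoms: none
Why: hydride reduction of the aryl ester to the benzylic alcohol; the hindered trisubstituted alkene and the ethers are inert to iBu2AlH, and the neutral work-up avoids ionising the electron-rich benzylic alcohol.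

Step 16
Reactants: 21 (2,4,5-triisopropoxy-3-{(E)-[(2S,4aR,8aS)-2,5,5,8a-tetramethyloctahydronaphthalen-1(2H)-ylidene]methyl}phenyl)methanol
Product: 22 2,4,5-triisopropoxy-3-{(E)-[(2S,4aR,8aS)-2,5,5,8a-tetramethyloctahydronaphthalen-1(2H)-ylidene]methyl}benzaldehyde
Conditions: MnO2 (excess), CH2Cl2, rt
Reagents that add atoms: none
Why: MnO2 oxidises benzylic alcohols selectively and stops at the aldehyde under neutral, heterogeneous conditions.

Step 17
Reactants: 22 2,4,5-triisopropoxy-3-{(E)-[(2S,4aR,8aS)-2,5,5,8a-tetramethyloctahydronaphthalen-1(2H)-ylidene]methyl}benzaldehyde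
Product: 23 2,4,5-trihydroxy-3-{(E)-[(2S,4aR,8aS)-2,5,5,8a-tetramethyloctahydronaphthalen-1(2H)-ylidene]methyl}benzaldehyde
Conditions: BCl3 (6 equiv), CH2Cl2, −78 to 0 °C; poured into cold aq. NaHCO3, argon
Reagents that add atoms: none
Why: Lewis acid cleavage of secondary alkyl aryl ethers; BCl3 binds each ether oxygen (first the one chelated to the formyl group) and chloride removes the isopropyl group as 2-chloropropane. No protic acid is present until the cold basic quench, which should protect the C9=C11 alkene; the stereocentres are remote from the reacting sites.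

Compound list
1 | nerol, (2Z)-3,7-dimethylocta-2,6-dien-1-ol | CC(C)=CCC/C(C)=C\CO | starting material
2 | (2Z)-6-(acetoxymercurio)-3,7-dimethyloct-2-ene-1,7-diol, racemic at C6, not isolated | CC(C)(O)C([Hg]OC(C)=O)CC/C(C)=C\CO | intermediate
3 | (2Z)-3,7-dimethyloct-2-ene-1,7-diol | CC(C)(O)CCC/C(C)=C\CO | intermediate
4 | (6Z)-8-chloro-2,6-dimethyloct-6-en-2-ol | CC(C)(O)CCC/C(C)=C\CCl | intermediate
5 | (2R)-3-bromo-2-methylpropan-1-ol | BrC[C@H](C)CO | starting material
6 | [(2R)-3-bromo-2-methylpropoxy](tert-butyl)dimethylsilane | BrC[C@H](C)CO[Si](C)(C)C(C)(C)C | intermediate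
7 | [(2R)-3-{[tert-butyl(dimethyl)silyl]oxy}-2-methylpropyl]magnesium bromide, not isolated | Br[Mg]C[C@H](C)CO[Si](C)(C)C(C)(C)C | intermediate
8 | (6Z,10S)-11-{[tert-butyl(dimethyl)silyl]oxy}-2,6,10-trimethylundec-6-en-2-ol | CC(C)(O)CCC/C(C)=C\CC[C@H](C)CO[Si](C)(C)C(C)(C)C | intermediate
9 | (2S,5Z)-2,6,10-trimethylundec-5-ene-1,10-diol | CC(C)(O)CCC/C(C)=C\CC[C@H](C)CO | intermediate
10 | (6Z,10S)-2,6,10-trimethyl-11-[(1-phenyl-1H-tetrazol-5-yl)sulfanyl]undec-6-en-2-ol | CC(C)(O)CCC/C(C)=C\CC[C@H](C)CSc1nnnn1-c1ccccc1 | intermediate
11 | (6Z,10S)-2,6,10-trimethyl-11-[(1-phenyl-1H-tetrazol-5-yl)sulfonyl]undec-6-en-2-ol | CC(C)(O)CCC/C(C)=C\CC[C@H](C)CS(=O)(=O)c1nnnn1-c1ccccc1 | intermediate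
12 | benzene-1,2,4-triol | Oc1ccc(O)c(O)c1 | starting material
13 | 1,2,4-triisopropoxybenzene | CC(C)Oc1ccc(OC(C)C)c(OC(C)C)c1 | intermediate
14 | (2,3,6-triisopropoxyphenyl)lithium, not isolated | [Li]c1c(OC(C)C)c(OC(C)C)ccc1OC(C)C | intermediate
15 | 2,3,6-triisopropoxybenzaldehyde | O=Cc1c(OC(C)C)c(OC(C)C)ccc1OC(C)C | intermediate
16 | 3-bromo-2,5,6-triisopropoxybenzaldehyde | O=Cc1c(OC(C)C)c(OC(C)C)cc(Br)c1OC(C)C | intermediate
17 | methyl 3-formyl-2,4,5-triisopropoxybenzoate | O=Cc1c(OC(C)C)c(OC(C)C)cc(C(=O)OC)c1OC(C)C | intermediate
18 | methyl 3-[(1E,3S,6Z)-11-hydroxy-3,7,11-trimethyldodeca-1,6-dien-1-yl]-2,4,5-triisopropoxybenzoate | CC(C)(O)CCC/C(C)=C\CC[C@H](C)/C=C/c1c(OC(C)C)c(OC(C)C)cc(C(=O)OC)c1OC(C)C | intermediate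
19 | methyl 3-[(1E,3S,6Z)-11-chloro-3,7,11-trimethyldodeca-1,6-dien-1-yl]-2,4,5-triisopropoxybenzoate | CC(C)(Cl)CCC/C(C)=C\CC[C@H](C)/C=C/c1c(OC(C)C)c(OC(C)C)cc(C(=O)OC)c1OC(C)C | intermediate
20 | methyl 2,4,5-triisopropoxy-3-{(E)-[(2S,4aR,8aS)-2,5,5,8a-tetramethyloctahydronaphthalen-1(2H)-ylidene]methyl}benzoate | C[C@H]1CC[C@@H]2C(C)(C)CCC[C@]2(C)/C1=C/c1c(OC(C)C)c(OC(C)C)cc(C(=O)OC)c1OC(C)C | intermediate
21 | (2,4,5-triisopropoxy-3-{(E)-[(2S,4aR,8aS)-2,5,5,8a-tetramethyloctahydronaphthalen-1(2H)-ylidene]methyl}phenyl)methanol | C[C@H]1CC[C@@H]2C(C)(C)CCC[C@]2(C)/C1=C/c1c(OC(C)C)c(OC(C)C)cc(CO)c1OC(C)C | intermediate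
22 | 2,4,5-triisopropoxy-3-{(E)-[(2S,4aR,8aS)-2,5,5,8a-tetramethyloctahydronaphthalen-1(2H)-ylidene]methyl}benzaldehyde | C[C@H]1CC[C@@H]2C(C)(C)CCC[C@]2(C)/C1=C/c1c(OC(C)C)c(OC(C)C)cc(C=O)c1OC(C)C | intermediate
23 | 2,4,5-trihydroxy-3-{(E)-[(2S,4aR,8aS)-2,5,5,8a-tetramethyloctahydronaphthalen-1(2H)-ylidene]methyl}benzaldehyde | C[C@H]1CC[C@@H]2C(C)(C)CCC[C@]2(C)/C1=C/c1c(O)c(O)cc(C=O)c1O | target

Total step count: 17. Longest linear sequence: 12 steps (steps 1, 2, 4, 5, 6, 7, 12, 13, 14, 15, 16, 17).

Least certain steps

The key step, step 14. What is most likely to go wrong is premature termination after ring A: the C10 cation may lose a proton or take chloride back because the hindered styrene, weakened by the ester and by SnCl4 held in the ester/ortho-ether chelate, captures it too slowly. A slower capture also loosens the antiperiplanar addition and would let trans-fused material form. The fallback runs the cyclisation on a more nucleophilic styrene that has bromine in place of the ester. It sets out from 11 and 16.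
- Julia–Kocienski olefination (KN(SiMe3)2, THF, −78 °C) would give (6Z,10S,11E)-12-(3-bromo-2,5,6-triisopropoxyphenyl)-2,6,10-trimethyldodeca-6,11-dien-2-ol F1.
- The α-chloroenamine would convert it into 1-bromo-3-[(1E,3S,6Z)-11-chloro-3,7,11-trimethyldodeca-1,6-dien-1-yl]-2,4,5-triisopropoxybenzene F2.
- SnCl4 and the pyridine base would cyclise it to 1-bromo-2,4,5-triisopropoxy-3-{(E)-[(2S,4aR,8aS)-2,5,5,8a-tetramethyloctahydronaphthalen-1(2H)-ylidene]methyl}benzene F3.
- Bromine–lithium exchange (t-BuLi, THF, −78 °C) and DMF would give the aldehyde, so the fallback returns to the route at 22.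

Step 13. The tertiary alkoxyiminium ion may eliminate to the isopropenyl and isopropylidene alkenes instead of collapsing to the chloride, and the chloride may ionise on handling. The fallback avoids the chloride altogether. From 18, trifluoroacetic anhydride and pyridine (CH2Cl2, −20 °C) would give methyl 2,4,5-triisopropoxy-3-[(1E,3S,6Z)-3,7,11-trimethyl-11-(trifluoroacetoxy)dodeca-1,6-dien-1-yl]benzoate F4. This tertiary ester would be ionised directly by SnCl4 with the same proton trap, returning to the route at 20.

Step 4. Three processes threaten it: attack at the γ-carbon, erosion of the Z geometry through an equilibrating allyl–copper species, and intramolecular O-allylation by the magnesium alkoxide to a vinyl-tetrahydropyran. The fallback changes the bond construction to a sulfone alkylation, in which the regiochemistry is fixed by the carbanion.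
- From 4, PhSO2Na in DMF would give (6Z)-2,6-dimethyl-8-(phenylsulfonyl)oct-6-en-2-ol F5.
- From 6, NaI in acetone (Finkelstein exchange) would give tert-butyl{[(2R)-3-iodo-2-methylpropyl]oxy}dimethylsilane F6.
- The dianion of F5 (n-BuLi, 2.1 equiv, THF/DMPU, −78 to −20 °C) would be alkylated by F6 to (6Z,10S)-11-{[tert-butyl(dimethyl)silyl]oxy}-2,6,10-trimethyl-8-(phenylsulfonyl)undec-6-en-2-ol F7.
- Reductive desulfonylation with LiBHEt3 and catalytic PdCl2(dppp), reduced in the flask to zerovalent palladium, at 0 °C would return to the route at 8.

Step 17. Acid-driven processes are the danger: protonation of the C9=C11 alkene, followed by migration into the ring or capture by the freed ortho phenol, while the last ether is still being cleaved; and air oxidation of the product during isolation. The fallback moves the ether cleavage away from the final product. It sets out from 20.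
- BCl3 would give methyl 2,4,5-trihydroxy-3-{(E)-[(2S,4aR,8aS)-2,5,5,8a-tetramethyloctahydronaphthalen-1(2H)-ylidene]methyl}benzoate F8, a robust chelated ester.
- tert-Butyldimethylsilyl triflate and 2,6-lutidine would give its tris(tert-butyldimethylsilyl) ether F9.
- iBu2AlH would give the corresponding benzylic alcohol F10, and MnO2 the corresponding aldehyde F11.
- Bu4NF buffered with acetic acid would release the phenols, so the fallback returns to the route at 23 without exposing the target to a Lewis acid.

Further compounds
F1 | step 14 | (6Z,10S,11E)-12-(3-bromo-2,5,6-triisopropoxyphenyl)-2,6,10-trimethyldodeca-6,11-dien-2-ol | CC(C)(O)CCC/C(C)=C\CC[C@H](C)/C=C/c1c(OC(C)C)c(OC(C)C)cc(Br)c1OC(C)C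
F2 | step 14 | 1-bromo-3-[(1E,3S,6Z)-11-chloro-3,7,11-trimethyldodeca-1,6-dien-1-yl]-2,4,5-triisopropoxybenzene | CC(C)(Cl)CCC/C(C)=C\CC[C@H](C)/C=C/c1c(OC(C)C)c(OC(C)C)cc(Br)c1OC(C)C
F3 | step 14 | 1-bromo-2,4,5-triisopropoxy-3-{(E)-[(2S,4aR,8aS)-2,5,5,8a-tetramethyloctahydronaphthalen-1(2H)-ylidene]methyl}benzene | C[C@H]1CC[C@@H]2C(C)(C)CCC[C@]2(C)/C1=C/c1c(OC(C)C)c(OC(C)C)cc(Br)c1OC(C)C
F4 | step 13 | methyl 2,4,5-triisopropoxy-3-[(1E,3S,6Z)-3,7,11-trimethyl-11-(trifluoroacetoxy)dodeca-1,6-dien-1-yl]benzoate | CC(C)(OC(=O)C(F)(F)F)CCC/C(C)=C\CC[C@H](C)/C=C/c1c(OC(C)C)c(OC(C)C)cc(C(=O)OC)c1OC(C)C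
F5 | step 4 | (6Z)-2,6-dimethyl-8-(phenylsulfonyl)oct-6-en-2-ol | CC(C)(O)CCC/C(C)=C\CS(=O)(=O)c1ccccc1
F6 | step 4 | tert-butyl{[(2R)-3-iodo-2-methylpropyl]oxy}dimethylsilane | IC[C@H](C)CO[Si](C)(C)C(C)(C)C
F7 | step 4 | (6Z,10S)-11-{[tert-butyl(dimethyl)silyl]oxy}-2,6,10-trimethyl-8-(phenylsulfonyl)undec-6-en-2-ol, both C8 epimers | CC(C)(O)CCC/C(C)=C\C(C[C@H](C)CO[Si](C)(C)C(C)(C)C)S(=O)(=O)c1ccccc1
F8 | step 17 | methyl 2,4,5-trihydroxy-3-{(E)-[(2S,4aR,8aS)-2,5,5,8a-tetramethyloctahydronaphthalen-1(2H)-ylidene]methyl}benzoate | C[C@H]1CC[C@@H]2C(C)(C)CCC[C@]2(C)/C1=C/c1c(O)c(O)cc(C(=O)OC)c1O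
F9 | step 17 | methyl 2,4,5-tris{[tert-butyl(dimethyl)silyl]oxy}-3-{(E)-[(2S,4aR,8aS)-2,5,5,8a-tetramethyloctahydronaphthalen-1(2H)-ylidene]methyl}benzoate | C[C@H]1CC[C@@H]2C(C)(C)CCC[C@]2(C)/C1=C/c1c(O[Si](C)(C)C(C)(C)C)c(O[Si](C)(C)C(C)(C)C)cc(C(=O)OC)c1O[Si](C)(C)C(C)(C)C
F10 | step 17 | (2,4,5-tris{[tert-butyl(dimethyl)silyl]oxy}-3-{(E)-[(2S,4aR,8aS)-2,5,5,8a-tetramethyloctahydronaphthalen-1(2H)-ylidene]methyl}phenyl)methanol | C[C@H]1CC[C@@H]2C(C)(C)CCC[C@]2(C)/C1=C/c1c(O[Si](C)(C)C(C)(C)C)c(O[Si](C)(C)C(C)(C)C)cc(CO)c1O[Si](C)(C)C(C)(C)C
F11 | step 17 | 2,4,5-tris{[tert-butyl(dimethyl)silyl]oxy}-3-{(E)-[(2S,4aR,8aS)-2,5,5,8a-tetramethyloctahydronaphthalen-1(2H)-ylidene]methyl}benzaldehyde | C[C@H]1CC[C@@H]2C(C)(C)CCC[C@]2(C)/C1=C/c1c(O[Si](C)(C)C(C)(C)C)c(O[Si](C)(C)C(C)(C)C)cc(C=O)c1O[Si](C)(C)C(C)(C)C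
A1 | alternative 1 | (4R)-3,5,5-trimethyl-4-[(3S)-3-methyl-4-nitrobutyl]cyclohex-2-en-1-one | C[C@@H](CC[C@@H]1C(C)(C)CC(=O)C=C1C)C[N+](=O)[O-]
A2 | alternative 1 | (5R,8S,9R,10S)-4,4,8,10-tetramethyl-9-nitro-cis-decalin-2-one (terpenoid numbering) | C[C@H]1CC[C@@H]2C(C)(C)CC(=O)C[C@]2(C)[C@@H]1[N+](=O)[O-]
A3 | alternative 2 | 2,4,4-trimethylcyclohex-2-en-1-one | CC1=CC(C)(C)CCC1=O
A4 | alternative 2 | tert-butyldimethyl{[(1E)-2-methylbuta-1,3-dien-1-yl]oxy}silane | C=C/C(C)=C/O[Si](C)(C)C(C)(C)C
A5 | alternative 2 | (5R,9R,10S)-9-{[tert-butyl(dimethyl)silyl]oxy}-4,4,8,10-tetramethyl-cis-octal-7-en-1-one (terpenoid numbering) | CC1=CC[C@@H]2C(C)(C)CCC(=O)[C@]2(C)[C@@H]1O[Si](C)(C)C(C)(C)C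
A6 | alternative 3 | methyl (2E)-5-[(1R,2S)-2-ethynyl-2,6,6-trimethylcyclohexyl]pent-2-enoate | COC(=O)/C=C/CC[C@@H]1C(C)(C)CCC[C@]1(C)C#C
A7 | alternative 3 | [3-(dimethoxymethyl)-2,5,6-tris(methoxymethoxy)phenyl]boronic acid | OB(O)c1c(OCOC)c(OCOC)cc(C(OC)OC)c1OCOC
A8 | alternative 3 | methyl 2-[(1E,2R,4aR,8aS)-1-{[3-(dimethoxymethyl)-2,5,6-tris(methoxymethoxy)phenyl]methylidene}-5,5,8a-trimethyldecahydronaphthalen-2-yl]acetate | COC(=O)C[C@H]1CC[C@@H]2C(C)(C)CCC[C@]2(C)/C1=C/c1c(OCOC)c(OCOC)cc(C(OC)OC)c1OCOC
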